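The route rests on making the hexasubstituted benzene ring by photochemical Wolff rearrangement and benzannulation of a dihydropyranyl diazo ketone with a chiral siloxyalkyne. The feature exploited is the alternation around the benzene ring of the chroman: oxygen on C5, C7 and C8a, carbon on C4a, C6 and C8. In one operation ketene carbonyl, ynol ether and ring enol ether become C5, C7 and C8a, the bonds C5–C6, C7–C8 and C4a–C5 form, and the arene is fused onto the existing pyran ring with O5 free and O7 silylated. The precursors are diazo ketone 12 (carrying C2 and C3) and ynol ether 23 (carrying the side-chain stereocenter and an allyl group as latent CH2CO2H).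

Key step: step 13

Remark: the target is taken to be isolable as the open hydroxy acid, so the last work-up avoids strong acid and heat, which would close the acid back onto the C5 hydroxyl.
Remark: conjugate bases formed by simple proton transfer (enolates, alkoxides, phenoxides, carboxylates) are described in the Why lines and are not numbered separately.
Remark: the tricyclic compounds 31–35 are named as pyrano[2,3-f]chromenes, whose positions 4, 5, 6, 8, 9 and 10 are the side-chain carbon, C7, C8, C2, C3 and C4 of the chroman; the running text keeps chroman numbering.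

Step 1
Reactants: 1 ethyl (S)-3-hydroxybutanoate
Product: 2 ethyl (2S,3S)-3-hydroxy-2-methylbutanoate
Conditions: LiN(iPr)2 (2.2 equiv), THF, −50 → −20 °C; MeI, DMPU, −78 → 0 °C
Reagents that add atoms: iodomethane, CI
Why: Fráter–Seebach alkylation, in which the dianion is a rigid lithium chelate and iodomethane should add to the enolate face opposite to the methyl group on the carbinol carbon, setting C2 as S (anti to the hydroxyl) while C3 comes from the chiral pool.

Step 2
Reactants: 2 ethyl (2S,3S)-3-hydroxy-2-methylbutanoate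
Product: 3 ethyl (2S,3S)-3-(benzyloxy)-2-methylbutanoate
Conditions: BnOC(=NH)CCl3 (1.5 equiv), CF3SO3H (5 mol %), CH2Cl2/cyclohexane, 0 °C → rt
Reagents that add atoms: benzyl 2,2,2-trichloroacetimidate, N=C(OCc1ccccc1)C(Cl)(Cl)Cl
Why: acid-catalysed O-benzylation with a trichloroacetimidate, chosen because no base is present and the β-hydroxy ester can therefore neither eliminate nor epimerize at C2.

Step 3
Reactants: 3 ethyl (2S,3S)-3-(benzyloxy)-2-methylbutanoate
Product: 5 ethyl (2E,4R,5S)-5-(benzyloxy)-4-methylhex-2-enoate, via aldehyde 4 (not isolated)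
Conditions: iBu2AlH (1.05 equiv), CH2Cl2, −78 °C; then Ph3P=CHCO2Et (1.5 equiv), −78 °C → rt
Reagents that add atoms: ethyl (triphenylphosphoranylidene)acetate, CCOC(=O)C=P(c1ccccc1)(c1ccccc1)c1ccccc1
Why: half-reduction of the ester to its aluminium hemiacetal followed by Wittig olefination in the same flask, so that the aldehyde is released only on warming and is trapped at once by the stabilized ylide before its α-stereocenter can epimerize (the alkene geometry is immaterial because it is hydrogenated next).

Step 4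
Reactants: 5 ethyl (2E,4R,5S)-5-(benzyloxy)-4-methylhex-2-enoate
Product: 7 (5R,6S)-5,6-dimethyltetrahydro-2H-pyran-2-one, via hydroxy ester 6 (not isolated)
Conditions: H2 (1 atm), Pd(OH)2/C, EtOH, rt; filter; TsOH·H2O (5 mol %), PhMe, 60 °C
Reagents that add atoms: none
Why: catalytic hydrogenation should saturate the enoate and cleave the benzyl ether in one operation, and acid-catalysed lactonization of the δ-hydroxy ester then closes the six-membered lactone without touching either stereocenter.

Step 5
Reactants: 7 (5R,6S)-5,6-dimethyltetrahydro-2H-pyran-2-one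
Product: 8 (2S,3R)-2,3-dimethyl-3,4-dihydro-2H-pyran-6-yl diphenyl phosphate
Conditions: KN(SiMe3)2 (1.2 equiv), (PhO)2P(O)Cl (1.3 equiv), THF/DMPU, −78 °C
Reagents that add atoms: diphenyl chlorophosphate, O=P(Cl)(Oc1ccccc1)Oc1ccccc1
Why: O-phosphorylation of the lactone enolate to the cyclic ketene acetal phosphate, a standard activation of lactones for cross-coupling, with deprotonation at the lactone α-carbon remote from both stereocenters.

Step 6
Reactants: 8 (2S,3R)-2,3-dimethyl-3,4-dihydro-2H-pyran-6-yl diphenyl phosphate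
Product: 10 1-[(2S,3R)-2,3-dimethyl-3,4-dihydro-2H-pyran-6-yl]ethanone, via ethoxydiene 9 (not isolated)
Conditions: Bu3SnC(OEt)=CH2 (1.3 equiv), Pd(PPh3)4 (5 mol %), LiCl (3 equiv), THF, reflux; then 0.5 M HCl, THF, 0 °C
Reagents that add atoms: tributyl(1-ethoxyvinyl)stannane, CCCC[Sn](CCCC)(CCCC)C(=C)OCC; water, O
Why: Stille coupling of the ketene acetal phosphate with an acetyl anion equivalent followed by enol ether hydrolysis, where the acyclic enol ether should be protonated at its terminal CH2 first and the resulting 2-acyl enol ether is deactivated toward further hydrolysis.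

Step 7
Reactants: 10 1-[(2S,3R)-2,3-dimethyl-3,4-dihydro-2H-pyran-6-yl]ethanone
Product: 12 2-diazo-1-[(2S,3R)-2,3-dimethyl-3,4-dihydro-2H-pyran-6-yl]ethanone, via trifluoroacetyl diketone 11 (not isolated)
Conditions: LiN(SiMe3)2 (1.1 equiv), THF, −78 °C; CF3CO2CH2CF3 (1.2 equiv); then 4-AcNHC6H4SO2N3 (1.5 equiv), Et3N, H2O (1 equiv), MeCN, rt
Reagents that add atoms: 4-acetamidobenzenesulfonyl azide, CC(=O)Nc1ccc(cc1)S(=O)(=O)N=[N+]=[N-]
Why: detrifluoroacetylative diazo transfer, in which the kinetic methyl enolate is trifluoroacetylated and the activated diketone accepts the diazo group while passing the trifluoroacetyl group to the sulfonamide, an established diazomethane-free way to α,β-unsaturated diazo ketones.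

Step 8
Reactants: 13 (S)-4-benzyloxazolidin-2-one; 14 pentanoyl chloride
Product: 15 (S)-4-benzyl-3-pentanoyloxazolidin-2-one
Conditions: n-BuLi (1.05 equiv), THF, −78 °C; then 14, −78 → 0 °C
Reagents that add atoms: none
Why: N-acylation of the lithiated oxazolidinone, the standard entry to the Evans imide.

Step 9
Reactants: 15 (S)-4-benzyl-3-pentanoyloxazolidin-2-one; 16 allyl bromide
Product: 17 (S)-4-benzyl-3-[(R)-2-propylpent-4-enoyl]oxazolidin-2-one
Conditions: NaN(SiMe3)2 (1.1 equiv), THF, −78 °C; then 16 (3 equiv), −78 → −40 °C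
Reagents that add atoms: none
Why: Evans asymmetric alkylation, in which the chelated (Z)-sodium enolate should be attacked by allyl bromide on the face opposite to the benzyl group of the auxiliary, setting the new stereocenter as R.

Step 10
Reactants: 17 (S)-4-benzyl-3-[(R)-2-propylpent-4-enoyl]oxazolidin-2-one
Product: 19 (R)-2-propylpent-4-enoic acid, via peracid 18 (not isolated)
Conditions: LiOH (2 equiv), H2O2 (30 %, 4 equiv), THF/H2O, 0 °C; then Na2SO3 (aq), 0 °C; 1 M HCl
Reagents that add atoms: hydrogen peroxide, OO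
Why: hydroperoxide cleavage of the imide, where the hydroperoxide anion attacks the exocyclic carbonyl selectively even in α-branched imides, sulfite reduces the peracid, and the cold, mildly basic medium should leave the α-stereocenter intact (auxiliary 13 is recovered).

Step 11
Reactants: 19 (R)-2-propylpent-4-enoic acid
Product: 20 ethyl (R)-2-propylpent-4-enoate
Conditions: EtI (1.5 equiv), K2CO3 (1.5 equiv), DMF, rt
Reagents that add atoms: iodoethane, CCI
Why: O-alkylation of the carboxylate (SN2 on iodoethane), which carbonate cannot enolize, so the stereocenter is untouched.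

Step 12
Reactants: 20 ethyl (R)-2-propylpent-4-enoate
Product: 23 triisopropyl{[(3R)-3-propylhex-5-en-1-yn-1-yl]oxy}silane, via dibromo enolate 21 (not isolated), via lithium ynolate 22 (not isolated)
Conditions: CH2Br2 (2.2 equiv), lithium 2,2,6,6-tetramethylpiperidide (2.1 equiv), THF, −78 °C; LiN(SiMe3)2 (1.1 equiv); n-BuLi (excess), −78 → 25 °C; then iPr3SiCl (excess), −78 → 0 °C
Reagents that add atoms: dibromomethane, BrCBr; chlorotriisopropylsilane, CC(C)[Si](Cl)(C(C)C)C(C)C
Why: Kowalski ester homologation stopped at the ynolate and O-silylated, in which dibromomethyllithium adds to the ester, the dibromo ketone is held as its enolate (which shields the α-stereocenter), bromine–lithium exchange triggers a carbenoid 1,2-shift of the sec-alkyl group with retention, and the bulky silyl chloride traps the ynolate on oxygen.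

Step 13
Reactants: 12 2-diazo-1-[(2S,3R)-2,3-dimethyl-3,4-dihydro-2H-pyran-6-yl]ethanone; 23 triisopropyl{[(3R)-3-propylhex-5-en-1-yn-1-yl]oxy}silane
Product: 28 (2S,3R)-6-[(4R)-hept-1-en-4-yl]-2,3-dimethyl-7-(triisopropylsilyloxy)chroman-5-ol, via vinylketene 24 (not isolated), via vinylcyclobutenone 25 (not isolated), via dienylketene 26 (not isolated), via cyclohexadienone 27 (not isolated)
Conditions: 12 (1.0 equiv), 23 (1.2 equiv), hν (254 nm, low-pressure Hg lamps, quartz tube), degassed ClCH2CH2Cl, 25 °C; then 80 °C in the dark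
Reagents that add atoms: none
Why: Light should expel N2 from 12 and the dihydropyranyl group shifts to the carbene carbon (Wolff rearrangement, which also makes the future C8–C8a bond) to give vinylketene 24, whose C=C bond adds [2+2] to the ynol ether so that the ketene carbonyl carbon (future C5) bonds to the alkyne carbon carrying the sec-alkyl group (C6) and the ketene α-carbon (C8) to the siloxy carbon (C7). Cyclobutenone 25 then opens by conrotatory 4π electrocyclic cleavage to dienylketene 26, whose ketene carbon closes onto the β-carbon of the ring enol ether by thermal disrotatory 6π electrocyclization (C4a–C5, the benzene ring, fused to the existing pyran ring), and dienone 27 tautomerizes to the phenol. The closest known reaction type is the Danheiser benzannulation in its photochemical diazo ketone variant with siloxyalkynes, which is established for cycloalkenyl and heteroaryl diazo ketones. No stereocenter is created, since the sp3 centres of 25 and 27 vanish on aromatization and C2, C3 and the side-chain centre are not enolizable under these neutral conditions. The step needs regioselectivity in the [2+2] addition, secured by the polarization of the ynol ether (its carbon β to oxygen is the nucleophile and attacks the electrophilic ketene carbon), and chemoselectivity for the alkyne over the allyl group, secured by the much higher nucleophilicity of the ynol ether.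

Step 14
Reactants: 28 (2S,3R)-6-[(4R)-hept-1-en-4-yl]-2,3-dimethyl-7-(triisopropylsilyloxy)chroman-5-ol
Product: 31 (4R,8S,9R)-8,9-dimethyl-4-propyl-5-(triisopropylsilyloxy)-3,4,9,10-tetrahydro-2H,8H-pyrano[2,3-f]chromen-2-ol (lactol on O5, epimers at C2), via diol 29 (not isolated), via hydroxy aldehyde 30 (not isolated)
Conditions: OsO4 (2 mol %), 4-methylmorpholine N-oxide (NMO, 1.5 equiv), acetone/H2O, rt; then NaIO4 (1.5 equiv), 0 °C
Reagents that add atoms: 4-methylmorpholine N-oxide, C[N+]1([O-])CCOCC1; osmium tetroxide (catalytic oxygen carrier), O=[Os](=O)(=O)=O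
Why: Upjohn dihydroxylation and periodate glycol cleavage (Lemieux–Johnson sequence) remove the terminal carbon, the glycol cleavage being much faster than periodate oxidation of the hindered phenol, and the aldehyde should be captured at once by the only free phenol (O5) as the six-membered lactol.

Step 15
Reactants: 31 lactol (5-silyloxy pyranochromen-2-ol)
Product: 32 (4R,8S,9R)-8,9-dimethyl-4-propyl-5-(triisopropylsilyloxy)-3,4,9,10-tetrahydro-2H,8H-pyrano[2,3-f]chromen-2-one
Conditions: nPr4N[RuO4] (5 mol %), NMO (1.5 equiv), 4 Å molecular sieves, CH2Cl2, rt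
Reagents that add atoms: none
Why: Ley–Griffith oxidation of the lactol to the lactone, mild enough for the electron-rich arene and the aryl silyl ether, after which the lactone masks both the C5 oxygen and the carboxyl group.

Step 16
Reactants: 32 silyl lactone (5-silyloxy pyranochromen-2-one)
Product: 33 (4R,8S,9R)-5-methoxy-8,9-dimethyl-4-propyl-3,4,9,10-tetrahydro-2H,8H-pyrano[2,3-f]chromen-2-one
Conditions: CsF (3 equiv), MeI (5 equiv), dry DMF, 0 °C → rt
Reagents that add atoms: iodomethane, CI
Why: fluoride cleavage of the aryl silyl ether with in situ Williamson methylation, in which the phenoxide should be methylated by excess iodomethane as it forms and so has little time to attack the aryl lactone, while O5 cannot be methylated because it is locked in the lactone.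

Step 17
Reactants: 33 methoxy lactone
Product: 34 (4R,8S,9R)-6-iodo-5-methoxy-8,9-dimethyl-4-propyl-3,4,9,10-tetrahydro-2H,8H-pyrano[2,3-f]chromen-2-one
Conditions: N-iodosuccinimide (1.05 equiv), CF3CO2H (10 mol %), MeCN, 0 °C → rt, dark
Reagents that add atoms: N-iodosuccinimide, O=C1CCC(=O)N1I
Why: electrophilic aromatic iodination at C8 of the chroman, the only unsubstituted ring carbon, which is activated by the ortho methoxy group, the ortho ring oxygen and the para acyloxy group.

Step 18
Reactants: 34 iodo lactone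
Product: 35 (4R,8S,9R)-5-methoxy-8,9-dimethyl-6-(3-methylbut-2-en-1-yl)-4-propyl-3,4,9,10-tetrahydro-2H,8H-pyrano[2,3-f]chromen-2-one
Conditions: Bu3SnCH2CH=CMe2 (1.5 equiv), Pd(PPh3)4 (5 mol %), DMF, 90 °C
Reagents that add atoms: tributyl(3-methylbut-2-en-1-yl)stannane, CCCC[Sn](CCCC)(CCCC)CC=C(C)C
Why: Stille coupling of the aryl iodide with a prenylstannane, in which reductive elimination from the allylpalladium intermediate at its less hindered CH2 terminus should give the linear prenyl group and the neutral conditions leave the lactone intact.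

Step 19
Reactants: 35 prenyl lactone
Product: 36 (3R)-3-[(2S,3R)-5-hydroxy-7-methoxy-2,3-dimethyl-8-(3-methylbut-2-en-1-yl)chroman-6-yl]hexanoic acid (target)
Conditions: LiOH (3 equiv), degassed THF/H2O, 0 °C → rt; then 1 M HCl to pH 4, 0 °C
Reagents that add atoms: lithium hydroxide, [Li+].[OH-]
Why: saponification of the aryl lactone, in which hydroxide opens the dihydrocoumarin ring to the phenoxide carboxylate and cold acidification only to pH 4 should release the hydroxy acid without relactonization or attack on the prenyl group.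

Compound list
1 | ethyl (S)-3-hydroxybutanoate | C[C@H](O)CC(=O)OCC | starting material
2 | ethyl (2S,3S)-3-hydroxy-2-methylbutanoate | CCOC(=O)[C@@H](C)[C@H](C)O | intermediate
3 | ethyl (2S,3S)-3-(benzyloxy)-2-methylbutanoate | CCOC(=O)[C@@H](C)[C@H](C)OCc1ccccc1 | intermediate
4 | (2S,3S)-3-(benzyloxy)-2-methylbutanal | O=C[C@@H](C)[C@H](C)OCc1ccccc1 | intermediate (not isolated)
5 | ethyl (2E,4R,5S)-5-(benzyloxy)-4-methylhex-2-enoate | CCOC(=O)/C=C/[C@@H](C)[C@H](C)OCc1ccccc1 | intermediate
6 | ethyl (4R,5S)-5-hydroxy-4-methylhexanoate | CCOC(=O)CC[C@@H](C)[C@H](C)O | intermediate (not isolated)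
7 | (5R,6S)-5,6-dimethyltetrahydro-2H-pyran-2-one | O=C1CC[C@@H](C)[C@H](C)O1 | intermediate
8 | (2S,3R)-2,3-dimethyl-3,4-dihydro-2H-pyran-6-yl diphenyl phosphate | O=P(Oc1ccccc1)(Oc1ccccc1)OC1=CC[C@@H](C)[C@H](C)O1 | intermediate
9 | (2S,3R)-6-(1-ethoxyethenyl)-2,3-dimethyl-3,4-dihydro-2H-pyran | CCOC(=C)C1=CC[C@@H](C)[C@H](C)O1 | intermediate (not isolated)
10 | 1-[(2S,3R)-2,3-dimethyl-3,4-dihydro-2H-pyran-6-yl]ethanone | CC(=O)C1=CC[C@@H](C)[C@H](C)O1 | intermediate
11 | 1-[(2S,3R)-2,3-dimethyl-3,4-dihydro-2H-pyran-6-yl]-4,4,4-trifluorobutane-1,3-dione | O=C(CC(=O)C(F)(F)F)C1=CC[C@@H](C)[C@H](C)O1 | intermediate (not isolated)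
12 | 2-diazo-1-[(2S,3R)-2,3-dimethyl-3,4-dihydro-2H-pyran-6-yl]ethanone | [N-]=[N+]=CC(=O)C1=CC[C@@H](C)[C@H](C)O1 | intermediate
13 | (S)-4-benzyloxazolidin-2-one | O=C1N[C@@H](Cc2ccccc2)CO1 | starting material
14 | pentanoyl chloride | CCCCC(Cl)=O | starting material
15 | (S)-4-benzyl-3-pentanoyloxazolidin-2-one | CCCCC(=O)N1[C@@H](Cc2ccccc2)COC1=O | intermediate
16 | allyl bromide | C=CCBr | starting material
17 | (S)-4-benzyl-3-[(R)-2-propylpent-4-enoyl]oxazolidin-2-one | CCC[C@H](CC=C)C(=O)N1[C@@H](Cc2ccccc2)COC1=O | intermediate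
18 | (R)-2-propylpent-4-eneperoxoic acid | CCC[C@H](CC=C)C(=O)OO | intermediate (not isolated)
19 | (R)-2-propylpent-4-enoic acid | CCC[C@H](CC=C)C(=O)O | intermediate
20 | ethyl (R)-2-propylpent-4-enoate | CCC[C@H](CC=C)C(=O)OCC | intermediate
21 | lithium (3R)-1,1-dibromo-3-propylhexa-1,5-dien-2-olate | CCC[C@H](CC=C)C([O-])=C(Br)Br.[Li+] | intermediate (not isolated)
22 | lithium (3R)-3-propylhex-5-en-1-yn-1-olate | CCC[C@H](CC=C)C#C[O-].[Li+] | intermediate (not isolated)
23 | triisopropyl{[(3R)-3-propylhex-5-en-1-yn-1-yl]oxy}silane | CCC[C@H](CC=C)C#CO[Si](C(C)C)(C(C)C)C(C)C | intermediate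
24 | 2-[(2S,3R)-2,3-dimethyl-3,4-dihydro-2H-pyran-6-yl]ethen-1-one (vinylketene) | O=C=CC1=CC[C@@H](C)[C@H](C)O1 | intermediate (not isolated)
25 | 4-[(2S,3R)-2,3-dimethyl-3,4-dihydro-2H-pyran-6-yl]-2-[(4R)-hept-1-en-4-yl]-3-(triisopropylsilyloxy)cyclobut-2-en-1-one (epimers at C4) | CCC[C@H](CC=C)C1=C(O[Si](C(C)C)(C(C)C)C(C)C)C(C2=CC[C@@H](C)[C@H](C)O2)C1=O | intermediate (not isolated)
26 | 4-[(2S,3R)-2,3-dimethyl-3,4-dihydro-2H-pyran-6-yl]-2-[(4R)-hept-1-en-4-yl]-3-(triisopropylsilyloxy)buta-1,3-dien-1-one (dienylketene) | CCC[C@H](CC=C)C(=C=O)C(O[Si](C(C)C)(C(C)C)C(C)C)=CC1=CC[C@@H](C)[C@H](C)O1 | intermediate (not isolated)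
27 | (2S,3R)-6-[(4R)-hept-1-en-4-yl]-2,3-dimethyl-7-(triisopropylsilyloxy)-2,3,4,4a-tetrahydro-5H-chromen-5-one (epimers at C4a) | CCC[C@H](CC=C)C1=C(O[Si](C(C)C)(C(C)C)C(C)C)C=C2O[C@@H](C)[C@H](C)CC2C1=O | intermediate (not isolated)
28 | (2S,3R)-6-[(4R)-hept-1-en-4-yl]-2,3-dimethyl-7-(triisopropylsilyloxy)chroman-5-ol | CCC[C@H](CC=C)c1c(O)c2C[C@@H](C)[C@H](C)Oc2cc1O[Si](C(C)C)(C(C)C)C(C)C | intermediate
29 | (4R)-4-[(2S,3R)-5-hydroxy-2,3-dimethyl-7-(triisopropylsilyloxy)chroman-6-yl]heptane-1,2-diol (epimers at C2 of the diol) | CCC[C@H](CC(O)CO)c1c(O)c2C[C@@H](C)[C@H](C)Oc2cc1O[Si](C(C)C)(C(C)C)C(C)C | intermediate (not isolated)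
30 | (3R)-3-[(2S,3R)-5-hydroxy-2,3-dimethyl-7-(triisopropylsilyloxy)chroman-6-yl]hexanal | CCC[C@H](CC=O)c1c(O)c2C[C@@H](C)[C@H](C)Oc2cc1O[Si](C(C)C)(C(C)C)C(C)C | intermediate (not isolated)
31 | (4R,8S,9R)-8,9-dimethyl-4-propyl-5-(triisopropylsilyloxy)-3,4,9,10-tetrahydro-2H,8H-pyrano[2,3-f]chromen-2-ol (epimers at C2) | CCC[C@H](CC(O)O3)c1c3c2C[C@@H](C)[C@H](C)Oc2cc1O[Si](C(C)C)(C(C)C)C(C)C | intermediate
32 | (4R,8S,9R)-8,9-dimethyl-4-propyl-5-(triisopropylsilyloxy)-3,4,9,10-tetrahydro-2H,8H-pyrano[2,3-f]chromen-2-one | CCC[C@H](CC(=O)O3)c1c3c2C[C@@H](C)[C@H](C)Oc2cc1O[Si](C(C)C)(C(C)C)C(C)C | intermediate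
33 | (4R,8S,9R)-5-methoxy-8,9-dimethyl-4-propyl-3,4,9,10-tetrahydro-2H,8H-pyrano[2,3-f]chromen-2-one | CCC[C@H](CC(=O)O3)c1c3c2C[C@@H](C)[C@H](C)Oc2cc1OC | intermediate
34 | (4R,8S,9R)-6-iodo-5-methoxy-8,9-dimethyl-4-propyl-3,4,9,10-tetrahydro-2H,8H-pyrano[2,3-f]chromen-2-one | CCC[C@H](CC(=O)O3)c1c3c2C[C@@H](C)[C@H](C)Oc2c(I)c1OC | intermediate
35 | (4R,8S,9R)-5-methoxy-8,9-dimethyl-6-(3-methylbut-2-en-1-yl)-4-propyl-3,4,9,10-tetrahydro-2H,8H-pyrano[2,3-f]chromen-2-one | CCC[C@H](CC(=O)O3)c1c3c2C[C@@H](C)[C@H](C)Oc2c(CC=C(C)C)c1OC | intermediate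
36 | (3R)-3-[(2S,3R)-5-hydroxy-7-methoxy-2,3-dimethyl-8-(3-methylbut-2-en-1-yl)chroman-6-yl]hexanoic acid | CCC[C@H](CC(=O)O)c1c(O)c2c(c(CC=C(C)C)c1OC)O[C@@H](C)[C@H](C)C2 | target

Total step count: 19. Longest linear sequence: 14 steps (steps 1–7, then 13–19).

Steps most likely to fail

Step 13. The photochemical cascade may be eroded by carbene side reactions, by dimerization of the vinylketene before it meets the ynol ether, or by photodegradation of the electron-rich phenol under the 254 nm light. The fallback makes the same vinylketene thermally. It sets out from diazo ketone 12, which is subjected to a silver-catalysed Wolff rearrangement in water (PhCO2Ag, Et3N, THF/H2O) to give 2-[(2S,3R)-2,3-dimethyl-3,4-dihydro-2H-pyran-6-yl]acetic acid F1. Under neutral conditions (1-chloro-N,N,2-trimethylprop-1-en-1-amine, CH2Cl2, 0 °C) this should give 2-[(2S,3R)-2,3-dimethyl-3,4-dihydro-2H-pyran-6-yl]acetyl chloride F2. Slow addition of F2 to Et3N and ynol ether 23 in toluene at 80 °C should generate ketene 24 by dehydrochlorination in the dark. The same cycloaddition, ring opening and electrocyclization through 25, 26 and 27 then comes back to the route at chromanol 28.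

Step 16. During the silyl-to-methyl exchange the aryl lactone may be opened by fluoride or by the phenoxide, which would lead to over-methylation or to acyl transfer between O5 and O7. The fallback carries out the exchange one oxidation level earlier, on a base-stable acetal. It sets out from lactol 31, which is converted (MeOH, HC(OMe)3, pyridinium p-toluenesulfonate) into the methyl acetal (4R,8S,9R)-2-methoxy-8,9-dimethyl-4-propyl-5-(triisopropylsilyloxy)-3,4,9,10-tetrahydro-2H,8H-pyrano[2,3-f]chromene F3. CsF and MeI in DMF should then give (4R,8S,9R)-2,5-dimethoxy-8,9-dimethyl-4-propyl-3,4,9,10-tetrahydro-2H,8H-pyrano[2,3-f]chromene F4. Mild aqueous acid (1 M HCl, THF) returns the lactol (4R,8S,9R)-5-methoxy-8,9-dimethyl-4-propyl-3,4,9,10-tetrahydro-2H,8H-pyrano[2,3-f]chromen-2-ol F5, and the perruthenate oxidation of step 15 (nPr4N[RuO4], NMO) comes back to the route at methoxy lactone 33.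

Step 18. Transmetalation may scramble the two allyl termini and deliver some of the 1,1-dimethylallyl isomer, or the coupling may stall at the doubly ortho-substituted iodide and end in protodeiodination. The fallback assembles the prenyl group in two operations. It sets out from iodide 34, which is coupled with Bu3SnCH2CH=CH2 (Pd(PPh3)4, DMF, 90 °C), where both allyl termini are equivalent, to give (4R,8S,9R)-6-allyl-5-methoxy-8,9-dimethyl-4-propyl-3,4,9,10-tetrahydro-2H,8H-pyrano[2,3-f]chromen-2-one F6. Olefin cross-metathesis of F6 with 2-methylbut-2-ene (second-generation Grubbs catalyst (H2IMes)(PCy3)Cl2Ru=CHPh, CH2Cl2, 40 °C) comes back to the route at prenyl lactone 35.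

Further compounds
F1 | step 13 | 2-[(2S,3R)-2,3-dimethyl-3,4-dihydro-2H-pyran-6-yl]acetic acid | OC(=O)CC1=CC[C@@H](C)[C@H](C)O1
F2 | step 13 | 2-[(2S,3R)-2,3-dimethyl-3,4-dihydro-2H-pyran-6-yl]acetyl chloride | ClC(=O)CC1=CC[C@@H](C)[C@H](C)O1
F3 | step 16 | (4R,8S,9R)-2-methoxy-8,9-dimethyl-4-propyl-5-(triisopropylsilyloxy)-3,4,9,10-tetrahydro-2H,8H-pyrano[2,3-f]chromene (epimers at C2) | CCC[C@H](CC(OC)O3)c1c3c2C[C@@H](C)[C@H](C)Oc2cc1O[Si](C(C)C)(C(C)C)C(C)C
F4 | step 16 | (4R,8S,9R)-2,5-dimethoxy-8,9-dimethyl-4-propyl-3,4,9,10-tetrahydro-2H,8H-pyrano[2,3-f]chromene (epimers at C2) | CCC[C@H](CC(OC)O3)c1c3c2C[C@@H](C)[C@H](C)Oc2cc1OC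
F5 | step 16 | (4R,8S,9R)-5-methoxy-8,9-dimethyl-4-propyl-3,4,9,10-tetrahydro-2H,8H-pyrano[2,3-f]chromen-2-ol (epimers at C2) | CCC[C@H](CC(O)O3)c1c3c2C[C@@H](C)[C@H](C)Oc2cc1OC
F6 | step 18 | (4R,8S,9R)-6-allyl-5-methoxy-8,9-dimethyl-4-propyl-3,4,9,10-tetrahydro-2H,8H-pyrano[2,3-f]chromen-2-one | CCC[C@H](CC(=O)O3)c1c3c2C[C@@H](C)[C@H](C)Oc2c(CC=C)c1OC
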